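The route rests on cutting the bond between C3 of the 5-hydroxyindole (rings A/B) and the central benzene (ring C). The ring C carbon next to that bond carries an oxygen (a methoxy oxygen in the target), which is first joined to the indole C2 carboxyl as an aryl ester. Palladium then links indole C3 to the ring C carbon ortho to that oxygen, forging the hindered biaryl bond and a six-membered lactone in one operation. The precursor is the 2,4,5-trimethoxyphenyl ester of a 5-benzyloxy-3-bromo-N-SEM-indole-2-carboxylic acid. Afterwards the lactone is opened and methylated, ring C is brominated para to the new bond, the 6-methoxyindole is attached by Suzuki coupling, and the carboxyl carbon leaves as CO2.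

Key step: step 6

Remark on the chemistry: the target has no stereocentre and no stereogenic axis (each aryl–indole bond of ring C is flanked by two methoxy groups), so no stereocontrol is needed; SEM = 2-(trimethylsilyl)ethoxymethyl on nitrogen, Boc = tert-butoxycarbonyl, Bpin = 4,4,5,5-tetramethyl-1,3,2-dioxaborolan-2-yl, rings D/E = the 6-methoxyindole.

Step 1
Reactants: 1 2,4,5-trimethoxybenzaldehyde
Product: 3 2,4,5-trimethoxyphenol, via 2,4,5-trimethoxyphenyl formate 2 (not isolated)
Conditions: mCPBA, CH2Cl2, 0 °C to rt; then K2CO3 (cat.), MeOH, rt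
Reagents that add atoms: mCPBA, OOC(=O)c1cccc(Cl)c1
Why: Dakin oxidation, in which the peracid adds to the aldehyde and the electron-rich aryl group migrates to oxygen (Baeyer–Villiger-type shift) to give the formate, which carbonate-catalysed methanolysis cleaves to the phenol.

Step 2
Reactants: 4 ethyl 5-(benzyloxy)-1H-indole-2-carboxylate
Product: 5 ethyl 5-(benzyloxy)-3-bromo-1H-indole-2-carboxylate
Conditions: NBS, DMF, 0 °C to rt
Reagents that add atoms: N-bromosuccinimide, O=C1CCC(=O)N1Br
Why: Electrophilic aromatic bromination, selective because C3 is the most nucleophilic carbon of an indole-2-carboxylate and the benzyloxy-bearing benzo ring reacts more slowly.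

Step 3
Reactants: 5 ethyl 5-(benzyloxy)-3-bromo-1H-indole-2-carboxylate
Product: 6 ethyl 5-(benzyloxy)-3-bromo-1-SEM-indole-2-carboxylate
Conditions: NaH, SEMCl, DMF, 0 °C to rt
Reagents that add atoms: 2-(trimethylsilyl)ethoxymethyl chloride, C[Si](C)(C)CCOCCl
Why: N-alkylation of the indolide anion (SN2 on the chloromethyl ether), the N–H of the 2-acylindole being acidic enough for clean deprotonation by NaH.

Step 4
Reactants: 6 ethyl 5-(benzyloxy)-3-bromo-1-SEM-indole-2-carboxylate
Product: 7 5-(benzyloxy)-3-bromo-1-SEM-indole-2-carboxylic acid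
Conditions: LiOH·H2O, THF/EtOH/H2O, 50 °C; then 1 M HCl to pH 3, 0 °C
Reagents that add atoms: lithium hydroxide, [Li+].[OH-]
Why: Ester saponification by acyl–oxygen cleavage; the aryl bromide, benzyl ether and SEM group are inert to hydroxide and to a brief cold acidification.

Step 5
Reactants: 7 5-(benzyloxy)-3-bromo-1-SEM-indole-2-carboxylic acid; 3 2,4,5-trimethoxyphenol
Product: 8 2,4,5-trimethoxyphenyl 5-(benzyloxy)-3-bromo-1-SEM-indole-2-carboxylate
Conditions: DCC, DMAP, CH2Cl2, 0 °C to rt
Reagents that add atoms: none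
Why: Steglich esterification, in which DCC activates the acid as the O-acylisourea and DMAP relays the acyl group to the phenol, while the protected indole nitrogen cannot compete as a nucleophile.

Step 6
Reactants: 8 2,4,5-trimethoxyphenyl 5-(benzyloxy)-3-bromo-1-SEM-indole-2-carboxylate
Product: 9 10-(benzyloxy)-1,2,4-trimethoxy-7-SEM-chromeno[3,4-b]indol-6(7H)-one (lactone with indole C3 bonded to the phenol carbon ortho to the ester oxygen)
Conditions: Pd(OAc)2 (10 mol%), PCy3·HBF4 (20 mol%), K2CO3 (2 equiv), PivOH (30 mol%), degassed DMA, 110 °C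
Reagents that add atoms: none
Why: Zerovalent palladium carrying PCy3, formed in the flask from Pd(OAc)2, adds oxidatively to the C3–Br bond of 8; bromide on the resulting divalent arylpalladium is exchanged for pivalate, which delivers concerted metalation–deprotonation at C6–H of the trimethoxyphenyl ring, and reductive elimination from the seven-membered diarylpalladacycle forms the bond between indole C3 and that carbon. The closest known reaction type is the palladium-catalysed intramolecular direct arylation of aryl 2-halobenzoates (ester-bridged biaryl lactone synthesis under carbonate–pivalate conditions). The one ring formed, the six-membered lactone (pyranone ring of the chromeno[3,4-b]indol-6-one), is closed by this C(sp2)–C(sp2) reductive elimination, the ester having already placed the two carbons in a 1,6 relationship. No stereocentre arises, and no stereogenic axis has to be controlled. The step needs site selectivity on the phenol ring and chemoselectivity at palladium: the three-atom C(=O)–O tether lets only the carbon ortho to the ester oxygen reach the metal (the other ortho position bears methoxy and the C–H between two methoxy groups is out of reach), and 8 holds a single carbon–halogen bond. The SEM group removes the acidic N–H, so no indolide can form and attack the aryl ester under the basic conditions.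

Step 7
Reactants: 9 10-(benzyloxy)-1,2,4-trimethoxy-7-SEM-chromeno[3,4-b]indol-6(7H)-one
Product: 11 methyl 5-(benzyloxy)-3-(2,3,5,6-tetramethoxyphenyl)-1-SEM-indole-2-carboxylate, via ring-opened hydroxyaryl methyl ester 10 (not isolated)
Conditions: K2CO3, MeOH/THF, rt; then MeI, 40 °C
Reagents that add atoms: methanol, CO; iodomethane, CI
Why: Transesterification of the aryl ester (lactone) by methoxide followed by Williamson O-methylation, the ring-opening equilibrium being drained because the released phenoxide is methylated irreversibly and cannot relactonise.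

Step 8
Reactants: 11 methyl 5-(benzyloxy)-3-(2,3,5,6-tetramethoxyphenyl)-1-SEM-indole-2-carboxylate
Product: 12 methyl 5-(benzyloxy)-3-(4-bromo-2,3,5,6-tetramethoxyphenyl)-1-SEM-indole-2-carboxylate
Conditions: NBS (1.05 equiv), anhydrous MeCN, 0 °C to rt, dark
Reagents that add atoms: N-bromosuccinimide, O=C1CCC(=O)N1Br
Why: Electrophilic aromatic bromination at the only C–H of ring C, which lies between two methoxy groups on a tetra-oxygenated benzene, whereas the indole is deactivated by its C2 ester, has C2 and C3 blocked and has C4 shielded by the orthogonal aryl group.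

Step 9
Reactants: 13 6-methoxy-1H-indole
Product: 14 tert-butyl 6-methoxy-1H-indole-1-carboxylate
Conditions: Boc2O, DMAP (cat.), MeCN, rt
Reagents that add atoms: di-tert-butyl dicarbonate, CC(C)(C)OC(=O)OC(=O)OC(C)(C)C
Why: N-acylation (Boc protection) under nucleophilic catalysis by DMAP; the carbamate protects nitrogen and shields C2 and C7 for the borylation that follows.

Step 10
Reactants: 14 tert-butyl 6-methoxy-1H-indole-1-carboxylate
Product: 15 tert-butyl 6-methoxy-3-(Bpin)-1H-indole-1-carboxylate
Conditions: [Ir(OMe)(cod)]2 (1.5 mol%), 4,4'-di-tert-butyl-2,2'-bipyridine (3 mol%), B2pin2 (1.0 equiv), THF, 60 °C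
Reagents that add atoms: bis(pinacolato)diboron, CC1(C)OB(OC1(C)C)B1OC(C)(C)C(C)(C)O1
Why: Iridium-catalysed aromatic C–H borylation under steric control: the Boc group blocks C2 and C7 and the methoxy group hinders C5 and C7, so the pyrrole C3–H is borylated.

Step 11
Reactants: 12 methyl 5-(benzyloxy)-3-(4-bromo-2,3,5,6-tetramethoxyphenyl)-1-SEM-indole-2-carboxylate; 15 tert-butyl 6-methoxy-3-(Bpin)-1H-indole-1-carboxylate
Product: 16 methyl 5-(benzyloxy)-3-[4-(1-Boc-6-methoxyindol-3-yl)-2,3,5,6-tetramethoxyphenyl]-1-SEM-indole-2-carboxylate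
Conditions: Pd(OAc)2 (5 mol%), SPhos (10 mol%), K3PO4, toluene/H2O (10:1), 90 °C
Reagents that add atoms: none
Why: Suzuki–Miyaura coupling, in which the bulky electron-rich biarylphosphine SPhos drives oxidative addition into the di-ortho-methoxy aryl bromide and transmetalation of the N-Boc indol-3-yl boronate, the flanked methyl ester is inert to K3PO4, and any Boc group lost here is removed anyway in step 12.

Step 12
Reactants: 16 methyl 5-(benzyloxy)-3-[4-(1-Boc-6-methoxyindol-3-yl)-2,3,5,6-tetramethoxyphenyl]-1-SEM-indole-2-carboxylate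
Product: 17 5-(benzyloxy)-3-[2,3,5,6-tetramethoxy-4-(6-methoxy-1H-indol-3-yl)phenyl]-1-SEM-indole-2-carboxylic acid
Conditions: KOH (excess), MeOH/THF/H2O, 70 °C; then 1 M HCl to pH 4, 0 °C
Reagents that add atoms: potassium hydroxide, [K+].[OH-]
Why: Saponification of the methyl ester with concurrent cleavage of the indole N-Boc carbamate by hydroxide; the benzyl ether, methyl ethers and SEM group are base-stable, so the forcing conditions a flanked ester needs are tolerated.

Step 13
Reactants: 17 5-(benzyloxy)-3-[2,3,5,6-tetramethoxy-4-(6-methoxy-1H-indol-3-yl)phenyl]-1-SEM-indole-2-carboxylic acid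
Product: 18 5-(benzyloxy)-3-[2,3,5,6-tetramethoxy-4-(6-methoxy-1H-indol-3-yl)phenyl]-1-SEM-1H-indole
Conditions: Cu2O (10 mol%), 1,10-phenanthroline (20 mol%), NMP/quinoline (3:1), 170 °C
Reagents that add atoms: none
Why: Copper-catalysed protodecarboxylation of an indole-2-carboxylic acid, in which the copper carboxylate loses CO2 to an indol-2-ylcopper species that is protonated, assisted by the twist that the flanking N-SEM and 3-aryl groups impose on the carboxylate.

Step 14
Reactants: 18 5-(benzyloxy)-3-[2,3,5,6-tetramethoxy-4-(6-methoxy-1H-indol-3-yl)phenyl]-1-SEM-1H-indole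
Product: 19 5-(benzyloxy)-3-[2,3,5,6-tetramethoxy-4-(6-methoxy-1H-indol-3-yl)phenyl]-1H-indole
Conditions: Bu4NF (TBAF, 1 M in THF), ethylenediamine, DMF, 80 °C
Reagents that add atoms: none
Why: Fluoride-induced SEM cleavage (attack at silicon, loss of ethene, then release of the N–CH2–O carbon as formaldehyde, which ethylenediamine traps as the aminal); benzyl and methyl ethers are inert to fluoride.

Step 15
Reactants: 19 5-(benzyloxy)-3-[2,3,5,6-tetramethoxy-4-(6-methoxy-1H-indol-3-yl)phenyl]-1H-indole
Product: 20 3-[2,3,5,6-tetramethoxy-4-(6-methoxy-1H-indol-3-yl)phenyl]-1H-indol-5-ol (CNP0234672.0)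
Conditions: H2 (1 atm), 10% Pd/C, EtOAc/MeOH, rt
Reagents that add atoms: none
Why: Catalytic hydrogenolysis of the benzyl aryl ether over palladium; the indole rings and methyl ethers are not reduced at one atmosphere and room temperature, so filtration and evaporation should give the target.

Compound list
1 | 2,4,5-trimethoxybenzaldehyde | COc1cc(OC)c(C=O)cc1OC | starting material
2 | 2,4,5-trimethoxyphenyl formate | COc1cc(OC)c(OC=O)cc1OC | intermediate
3 | 2,4,5-trimethoxyphenol | COc1cc(OC)c(O)cc1OC | intermediate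
4 | ethyl 5-(benzyloxy)-1H-indole-2-carboxylate | CCOC(=O)c1cc2cc(OCc3ccccc3)ccc2[nH]1 | starting material
5 | ethyl 5-(benzyloxy)-3-bromo-1H-indole-2-carboxylate | CCOC(=O)c1[nH]c2ccc(OCc3ccccc3)cc2c1Br | intermediate
6 | ethyl 5-(benzyloxy)-3-bromo-1-{[2-(trimethylsilyl)ethoxy]methyl}-1H-indole-2-carboxylate | CCOC(=O)c1n(COCC[Si](C)(C)C)c2ccc(OCc3ccccc3)cc2c1Br | intermediate
7 | 5-(benzyloxy)-3-bromo-1-{[2-(trimethylsilyl)ethoxy]methyl}-1H-indole-2-carboxylic acid | OC(=O)c1n(COCC[Si](C)(C)C)c2ccc(OCc3ccccc3)cc2c1Br | intermediate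
8 | 2,4,5-trimethoxyphenyl 5-(benzyloxy)-3-bromo-1-{[2-(trimethylsilyl)ethoxy]methyl}-1H-indole-2-carboxylate | COc1cc(OC)c(OC(=O)c2c(Br)c3cc(OCc4ccccc4)ccc3n2COCC[Si](C)(C)C)cc1OC | intermediate
9 | 10-(benzyloxy)-1,2,4-trimethoxy-7-{[2-(trimethylsilyl)ethoxy]methyl}chromeno[3,4-b]indol-6(7H)-one | COc1cc(OC)c2OC(=O)c3n(COCC[Si](C)(C)C)c4ccc(OCc5ccccc5)cc4c3-c2c1OC | intermediate
10 | methyl 5-(benzyloxy)-3-(2-hydroxy-3,5,6-trimethoxyphenyl)-1-{[2-(trimethylsilyl)ethoxy]methyl}-1H-indole-2-carboxylate (formed as its potassium phenoxide) | COC(=O)c1n(COCC[Si](C)(C)C)c2ccc(OCc3ccccc3)cc2c1-c4c(O)c(OC)cc(OC)c4OC | intermediate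
11 | methyl 5-(benzyloxy)-3-(2,3,5,6-tetramethoxyphenyl)-1-{[2-(trimethylsilyl)ethoxy]methyl}-1H-indole-2-carboxylate | COC(=O)c1n(COCC[Si](C)(C)C)c2ccc(OCc3ccccc3)cc2c1-c4c(OC)c(OC)cc(OC)c4OC | intermediate
12 | methyl 5-(benzyloxy)-3-(4-bromo-2,3,5,6-tetramethoxyphenyl)-1-{[2-(trimethylsilyl)ethoxy]methyl}-1H-indole-2-carboxylate | COC(=O)c1n(COCC[Si](C)(C)C)c2ccc(OCc3ccccc3)cc2c1-c4c(OC)c(OC)c(Br)c(OC)c4OC | intermediate
13 | 6-methoxy-1H-indole | COc1ccc2cc[nH]c2c1 | starting material
14 | tert-butyl 6-methoxy-1H-indole-1-carboxylate | COc1ccc2ccn(C(=O)OC(C)(C)C)c2c1 | intermediate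
15 | tert-butyl 6-methoxy-3-(4,4,5,5-tetramethyl-1,3,2-dioxaborolan-2-yl)-1H-indole-1-carboxylate | COc1ccc2c(B3OC(C)(C)C(C)(C)O3)cn(C(=O)OC(C)(C)C)c2c1 | intermediate
16 | methyl 5-(benzyloxy)-3-{4-[1-(tert-butoxycarbonyl)-6-methoxy-1H-indol-3-yl]-2,3,5,6-tetramethoxyphenyl}-1-{[2-(trimethylsilyl)ethoxy]methyl}-1H-indole-2-carboxylate | COC(=O)c1n(COCC[Si](C)(C)C)c2ccc(OCc3ccccc3)cc2c1-c4c(OC)c(OC)c(-c5cn(C(=O)OC(C)(C)C)c6cc(OC)ccc56)c(OC)c4OC | intermediate
17 | 5-(benzyloxy)-3-[2,3,5,6-tetramethoxy-4-(6-methoxy-1H-indol-3-yl)phenyl]-1-{[2-(trimethylsilyl)ethoxy]methyl}-1H-indole-2-carboxylic acid | OC(=O)c1n(COCC[Si](C)(C)C)c2ccc(OCc3ccccc3)cc2c1-c4c(OC)c(OC)c(-c5c[nH]c6cc(OC)ccc56)c(OC)c4OC | intermediate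
18 | 5-(benzyloxy)-3-[2,3,5,6-tetramethoxy-4-(6-methoxy-1H-indol-3-yl)phenyl]-1-{[2-(trimethylsilyl)ethoxy]methyl}-1H-indole | C[Si](C)(C)CCOCn1cc(-c4c(OC)c(OC)c(-c5c[nH]c6cc(OC)ccc56)c(OC)c4OC)c2cc(OCc3ccccc3)ccc21 | intermediate
19 | 5-(benzyloxy)-3-[2,3,5,6-tetramethoxy-4-(6-methoxy-1H-indol-3-yl)phenyl]-1H-indole | COc1ccc2c(-c3c(OC)c(OC)c(-c4c[nH]c5ccc(OCc6ccccc6)cc45)c(OC)c3OC)c[nH]c2c1 | intermediate
20 | 3-[2,3,5,6-tetramethoxy-4-(6-methoxy-1H-indol-3-yl)phenyl]-1H-indol-5-ol (CNP0234672.0) | COc1ccc2c(-c3c(OC)c(OC)c(-c4c[nH]c5ccc(O)cc45)c(OC)c3OC)c[nH]c2c1 | target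

Total step count: 15.
Longest linear sequence: 12 steps (from 4 to 20 through steps 2 to 8 and 11 to 15).

Steps most likely to fail

Step 6. C–H palladation may be slow, because the aryl ester prefers the rotamer that holds the phenol ring away from palladium and the reacting carbon is electron-rich and flanked by methoxy. The arylpalladium bromide would then be reduced with loss of bromine, or the activated aryl ester would be cleaved by carbonate or pivalate. The fallback replaces the tethered arylation by an intermolecular Suzuki–Miyaura coupling and sets out from 7. O-Methylation (MeI, K2CO3, DMF) gives methyl 5-(benzyloxy)-3-bromo-1-SEM-indole-2-carboxylate F1. Purchased 1,2,4,5-tetramethoxybenzene F2 is lithiated between two methoxy groups (n-BuLi, THF, 0 °C) and quenched with B(OiPr)3 and aqueous acid to give (2,3,5,6-tetramethoxyphenyl)boronic acid F3. Coupling of F1 with F3 (Pd(OAc)2, SPhos, K3PO4, toluene/H2O, 90 °C) comes back to the route at 11.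

Step 8. The electrophile may show poor chemoselectivity, brominating the benzyloxy-bearing benzo ring of the indole, or the tetramethoxybenzene may suffer oxidative demethylation towards a quinone. The fallback uses deprotonative metalation instead of electrophilic substitution and sets out from 11. The C–H flanked by two methoxy groups is metalated with the ester-tolerant hindered amide base TMP2Mg·2LiCl (THF, 0 °C) and quenched with iodine to give methyl 5-(benzyloxy)-3-(4-iodo-2,3,5,6-tetramethoxyphenyl)-1-SEM-indole-2-carboxylate F4. Suzuki coupling of F4 with 15 under the conditions of step 11 comes back at 16.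

Step 11. Protodeboronation of the indol-3-yl boronate and hydrolytic loss of its Boc group may outpace transmetalation to the hindered arylpalladium, so that the bromide is returned or reduced. The fallback is a Negishi coupling under anhydrous, base-free conditions with an organozinc in place of the boronate, and it sets out from 13. C3 iodination (I2, KOH, DMF) gives 3-iodo-6-methoxy-1H-indole F5, which is acylated without purification (Boc2O, DMAP, CH2Cl2) to tert-butyl 3-iodo-6-methoxy-1H-indole-1-carboxylate F6. Zinc insertion (Zn dust, LiCl, THF, 40 °C) gives [1-(tert-butoxycarbonyl)-6-methoxy-1H-indol-3-yl]zinc iodide F7. Coupling of F7 with 12 (Pd(OAc)2, SPhos, THF, 60 °C) comes back at 16.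

Further compounds
F1 | step 6 | methyl 5-(benzyloxy)-3-bromo-1-{[2-(trimethylsilyl)ethoxy]methyl}-1H-indole-2-carboxylate | COC(=O)c1n(COCC[Si](C)(C)C)c2ccc(OCc3ccccc3)cc2c1Br
F2 | step 6 | 1,2,4,5-tetramethoxybenzene (purchased) | COc1cc(OC)c(OC)cc1OC
F3 | step 6 | (2,3,5,6-tetramethoxyphenyl)boronic acid | COc1cc(OC)c(OC)c(B(O)O)c1OC
F4 | step 8 | methyl 5-(benzyloxy)-3-(4-iodo-2,3,5,6-tetramethoxyphenyl)-1-{[2-(trimethylsilyl)ethoxy]methyl}-1H-indole-2-carboxylate | COC(=O)c1n(COCC[Si](C)(C)C)c2ccc(OCc3ccccc3)cc2c1-c4c(OC)c(OC)c(I)c(OC)c4OC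
F5 | step 11 | 3-iodo-6-methoxy-1H-indole | COc1ccc2c(I)c[nH]c2c1
F6 | step 11 | tert-butyl 3-iodo-6-methoxy-1H-indole-1-carboxylate | COc1ccc2c(I)cn(C(=O)OC(C)(C)C)c2c1
F7 | step 11 | [1-(tert-butoxycarbonyl)-6-methoxy-1H-indol-3-yl]zinc iodide | COc1ccc2c([Zn]I)cn(C(=O)OC(C)(C)C)c2c1
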